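The target is traced back to an oxirane spanning C2–C3 on the face of the C1 hydroxyl, and from there to an achiral cyclohexa-2,5-dienol. The feature exploited is the hidden mirror plane of the six-membered ring through C1 and C4: the quaternary carbinol C1 (carrying C7H2OBz) lies on it, the alkenes C2=C3 and C5=C6 are enantiotopic, and C3–O is cis to C1–OH in the target. A chiral hafnium–bishydroxamate peroxide catalyst anchored on the C1 alkoxide epoxidises one alkene, closing the oxirane and fixing C1, C2 and C3 in one operation. The precursor, (1-hydroxycyclohexa-2,5-dien-1-yl)methyl benzoate, derives from Birch reduction of benzoic acid.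

Key step: step 6

Remark (numbering and configuration): C1 = quaternary carbinol bearing C7 (CH2O), C2 and C3 = acetoxy carbons, C4=C5 = target alkene, C6 = benzoyloxy carbon. Read from the target SMILES, O1, O3 and O6 lie on one ring face and O2 and C7 on the other; the target is (1S,2S,3R,6S). All names below use this numbering.

Assumption: the sense of induction of the bishydroxamic acid ligand on this cyclic dienol is fixed in a first small run. The two enantiomers of the ligand are equally available, and that run settles the choice.

Step 1
Reactants: 1 benzoic acid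
Product: 2 cyclohexa-2,5-diene-1-carboxylic acid
Conditions: Na, NH3(l), EtOH, −78 °C; NH4Cl; then aq. HCl (pH 3), 0 °C
Reagents that add atoms: none
Why: Birch reduction: the carboxylate directs electron and proton delivery to the ipso and para carbons, so the skipped 2,5-diene acid should form; no stereocentre is created.

Step 2
Reactants: 2 cyclohexa-2,5-diene-1-carboxylic acid
Product: 3 methyl cyclohexa-2,5-diene-1-carboxylate
Conditions: TMSCHN2, MeOH/PhMe, 0 °C
Reagents that add atoms: (trimethylsilyl)diazomethane, C[Si](C)(C)C=[N+]=[N-]
Why: O-methylation of the carboxylic acid by the diazoalkane runs under neutral conditions, which should keep the skipped diene out of conjugation; no stereocentre.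

Step 3
Reactants: 3 methyl cyclohexa-2,5-diene-1-carboxylate
Product: 5 methyl 1-hydroxycyclohexa-2,5-diene-1-carboxylate, via potassium dienolate 4 (not isolated)
Conditions: KHMDS, THF, −78 °C; then 2-(phenylsulfonyl)-3-phenyloxaziridine, −78 °C; AcOH quench
Reagents that add atoms: 2-(phenylsulfonyl)-3-phenyloxaziridine, O=S(=O)(N1OC1c1ccccc1)c1ccccc1
Why: Oxaziridine hydroxylation of an ester enolate (Davis oxidation): the cross-conjugated dienolate should react at C1, as in its C1 alkylations, by attack on the oxaziridine oxygen, and the ester group then disfavours ionisation of the new carbinol; C1 stays on the mirror plane, so no stereocentre arises.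

Step 4
Reactants: 5 methyl 1-hydroxycyclohexa-2,5-diene-1-carboxylate
Product: 6 1-(hydroxymethyl)cyclohexa-2,5-dien-1-ol
Conditions: LiAlH4, Et2O, 0 °C; then H2O, 15% NaOH, H2O
Reagents that add atoms: none
Why: Hydride reduction of the ester to the primary alcohol; the basic work-up should protect the acid-labile bis-allylic tertiary carbinol.

Step 5
Reactants: 6 1-(hydroxymethyl)cyclohexa-2,5-dien-1-ol; 7 benzoyl chloride
Product: 8 (1-hydroxycyclohexa-2,5-dien-1-yl)methyl benzoate
Conditions: BzCl (1.05 equiv), Et3N, DMAP (5 mol %), CH2Cl2, −40 → 0 °C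
Reagents that add atoms: benzoyl chloride (7), O=C(Cl)c1ccccc1
Why: DMAP-catalysed acylation should take the unhindered primary hydroxyl and leave the tertiary bis-allylic one, while the amine keeps the medium basic; no stereocentre.

Step 6
Reactants: 8 (1-hydroxycyclohexa-2,5-dien-1-yl)methyl benzoate
Product: 9 [(1R,2R,3R)-2,3-epoxy-1-hydroxycyclohex-5-en-1-yl]methyl benzoate
Conditions: Hf(OtBu)4 (10 mol %), trans-cyclohexane-1,2-diamine-derived C2-symmetric bishydroxamic acid (BHA, 12 mol %; enantiomer chosen for the configuration of 9), cumene hydroperoxide (1.2 equiv), 4 Å MS, PhMe, 0 °C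
Reagents that add atoms: cumene hydroperoxide, CC(C)(OO)c1ccccc1
Why: The C1 hydroxyl exchanges onto the hafnium(IV) bishydroxamate, the hydroperoxide binds to the same metal, and its distal oxygen is passed within the complex to the C2=C3 π bond in a concerted spiro-type transition state. The closest known reaction type is the enantioselective epoxidation of tertiary allylic alcohols by chiral bishydroxamic acid complexes of group 4 and 5 metals, including the desymmetrisation of divinyl carbinols. The oxirane closes by suprafacial oxygen-atom transfer, both C–O bonds forming on one face in a single event and not by a stepwise cyclisation. C2 and C3 are set by the C1–O–Hf tether, which confines delivery to the hydroxyl face, and C1 becomes stereogenic through the choice between the two enantiotopic alkenes, which the C2-symmetric ligand makes. The step needs enantiotopic-group selectivity, syn facial selectivity, mono-epoxidation and survival of the dienol: O7 is masked as a benzoate so that the only directing hydroxyl lies on the mirror plane, the β-benzoyloxy group retards ionisation at C1, and the medium is a basic alkoxide one. A small excess of oxidant should raise the enantiomeric purity, since the minor enantiomer still carries the catalyst-preferred alkene and is drained faster into the meso bis-epoxide.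

Step 7
Reactants: 9 [(1R,2R,3R)-2,3-epoxy-1-hydroxycyclohex-5-en-1-yl]methyl benzoate
Product: 12 [(1R,2S,3R)-1,2,3-trihydroxycyclohex-5-en-1-yl]methyl benzoate, via dioxanylium ion 10 (not isolated), via hemi-orthoester 11 (not isolated)
Conditions: BF3·OEt2 (1.2 equiv), CH2Cl2, −78 → −30 °C; then H2O/THF, 0 °C; aq. NaHCO3
Reagents that add atoms: water, O
Why: Anchimeric assistance: the carbonyl oxygen of the C7 benzoate should open the activated oxirane at C2 in a 6-exo-tet attack anti to the oxirane oxygen, inverting C2 and leaving C3–O untouched; water then adds to the 2-phenyl-1,3-dioxan-2-ylium ion, and the ortho-acid should collapse by loss of the more acidic and more crowded secondary O2, returning the benzoyl group to primary O7.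

Step 8
Reactants: 12 [(1R,2S,3R)-1,2,3-trihydroxycyclohex-5-en-1-yl]methyl benzoate; 13 acetic anhydride
Product: 14 [(1R,2S,3R)-2,3-diacetoxy-1-hydroxycyclohex-5-en-1-yl]methyl benzoate
Conditions: Ac2O, pyridine, rt
Reagents that add atoms: acetic anhydride (13), CC(=O)OC(C)=O
Why: Pyridine-mediated acetylation should esterify the two secondary hydroxyls, whereas the tertiary C1 hydroxyl stays free in the absence of DMAP; no stereocentre is touched.

Step 9
Reactants: 14 [(1R,2S,3R)-2,3-diacetoxy-1-hydroxycyclohex-5-en-1-yl]methyl benzoate
Product: 15 [(1S,2S,3R,5S,6S)-2,3-diacetoxy-5,6-epoxy-1-hydroxycyclohexyl]methyl benzoate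
Conditions: VO(acac)2 (5 mol %), TBHP (in decane), CH2Cl2, 0 °C → rt
Reagents that add atoms: tert-butyl hydroperoxide, CC(C)(C)OO
Why: Vanadium-catalysed hydroxyl-directed epoxidation: the C1 vanadate ester should deliver the peroxide oxygen to the face of C5=C6 cis to C1–OH, the only free hydroxyl now that O2 and O3 are acetylated, so C5 and C6 are set by substrate control.

Step 10
Reactants: 15 [(1S,2S,3R,5S,6S)-2,3-diacetoxy-5,6-epoxy-1-hydroxycyclohexyl]methyl benzoate
Product: 16 [(1S,2S,3R,5R,6R)-2,3-diacetoxy-1,6-dihydroxy-5-(phenylselanyl)cyclohexyl]methyl benzoate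
Conditions: (PhSe)2, NaBH4, EtOH, 0 °C; AcOH; then 15, THF, rt
Reagents that add atoms: diphenyl diselenide, c1ccc(cc1)[Se][Se]c1ccccc1
Why: SN2 opening of the epoxide by the soft selenium nucleophile should occur with inversion at C5 and not at the neopentyl-type C6 next to quaternary C1, so C6–O keeps its cis relation to C1–OH; the acetic acid buffer prevents alkoxide-induced loss or migration of the three esters.

Step 11
Reactants: 16 [(1S,2S,3R,5R,6R)-2,3-diacetoxy-1,6-dihydroxy-5-(phenylselanyl)cyclohexyl]methyl benzoate
Product: 18 [(1S,2S,3R,6S)-2,3-diacetoxy-1,6-dihydroxycyclohex-4-en-1-yl]methyl benzoate, via selenoxide 17 (not isolated)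
Conditions: 30% H2O2, pyridine, CH2Cl2, 0 °C → rt
Reagents that add atoms: none
Why: Selenoxide syn-elimination: the selenoxide should abstract a cis hydrogen from C4 and not from the carbinol carbon C6 (elimination away from oxygen), giving C4=C5 and the allylic C6 alcohol without touching a stereocentre; pyridine buffers the selenium acids.

Step 12
Reactants: 18 [(1S,2S,3R,6S)-2,3-diacetoxy-1,6-dihydroxycyclohex-4-en-1-yl]methyl benzoate; 7 benzoyl chloride
Product: 19 [(1S,2S,3R,6S)-2,3-diacetoxy-6-(benzoyloxy)-1-hydroxycyclohex-4-en-1-yl]methyl benzoate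
Conditions: BzCl, pyridine, DMAP (cat.), CH2Cl2, 0 °C → rt
Reagents that add atoms: benzoyl chloride (7), O=C(Cl)c1ccccc1
Why: DMAP-catalysed O-benzoylation of the secondary allylic hydroxyl proceeds with retention at C6, while the tertiary C1 hydroxyl, flanked by three substituted carbons, should not react.

Compound list

1 | benzoic acid | OC(=O)c1ccccc1 | starting material
2 | cyclohexa-2,5-diene-1-carboxylic acid | OC(=O)C1C=CCC=C1 | intermediate
3 | methyl cyclohexa-2,5-diene-1-carboxylate | COC(=O)C1C=CCC=C1 | intermediate
4 | potassium dienolate of 3, potassium (cyclohexa-2,5-dien-1-ylidene)(methoxy)methanolate | COC(=C1C=CCC=C1)[O-].[K+] | intermediate (not isolated)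
5 | methyl 1-hydroxycyclohexa-2,5-diene-1-carboxylate | COC(=O)C1(O)C=CCC=C1 | intermediate
6 | 1-(hydroxymethyl)cyclohexa-2,5-dien-1-ol | OCC1(O)C=CCC=C1 | intermediate
7 | benzoyl chloride | O=C(Cl)c1ccccc1 | starting material
8 | (1-hydroxycyclohexa-2,5-dien-1-yl)methyl benzoate | O=C(OCC1(O)C=CCC=C1)c1ccccc1 | intermediate
9 | [(1R,2R,3R)-2,3-epoxy-1-hydroxycyclohex-5-en-1-yl]methyl benzoate (oxirane oxygen cis to C1–OH) | O1[C@@H]2CC=C[C@@](O)(COC(=O)c3ccccc3)[C@H]12 | intermediate
10 | 2-phenyl-1,3-dioxan-2-ylium ion cis-fused to the cyclohexene at C1–C2 (ring oxygens O7 and O2; C1–OH free; O3 bound to BF3) | F[B-](F)(F)O[C@@H]1CC=C[C@@]2(O)COC(c3ccccc3)=[O+][C@@H]12 | intermediate (not isolated)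
11 | 2-hydroxy-2-phenyl-1,3-dioxane hemi-orthoester cis-fused at C1–C2 (C1–OH and C3–OH free; ortho carbon unassigned) | O[C@@H]1CC=C[C@@]2(O)COC(O)(c3ccccc3)O[C@@H]12 | intermediate (not isolated)
12 | [(1R,2S,3R)-1,2,3-trihydroxycyclohex-5-en-1-yl]methyl benzoate (O2 trans to O1, O3 cis to O1) | O[C@@H]1CC=C[C@@](O)(COC(=O)c2ccccc2)[C@H]1O | intermediate
13 | acetic anhydride | CC(=O)OC(C)=O | starting material
14 | [(1R,2S,3R)-2,3-diacetoxy-1-hydroxycyclohex-5-en-1-yl]methyl benzoate | CC(=O)O[C@@H]1CC=C[C@@](O)(COC(=O)c2ccccc2)[C@H]1OC(C)=O | intermediate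
15 | [(1S,2S,3R,5S,6S)-2,3-diacetoxy-5,6-epoxy-1-hydroxycyclohexyl]methyl benzoate (oxirane oxygen cis to C1–OH) | CC(=O)O[C@@H]1C[C@@H]2O[C@@H]2[C@@](O)(COC(=O)c3ccccc3)[C@H]1OC(C)=O | intermediate
16 | [(1S,2S,3R,5R,6R)-2,3-diacetoxy-1,6-dihydroxy-5-(phenylselanyl)cyclohexyl]methyl benzoate (Se trans to O6, O6 cis to O1) | CC(=O)O[C@@H]1C[C@@H]([Se]c2ccccc2)[C@H](O)[C@@](O)(COC(=O)c3ccccc3)[C@H]1OC(C)=O | intermediate
17 | Se-oxide of 16 (both configurations at selenium) | CC(=O)O[C@@H]1C[C@@H]([Se](=O)c2ccccc2)[C@H](O)[C@@](O)(COC(=O)c3ccccc3)[C@H]1OC(C)=O | intermediate (not isolated)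
18 | [(1S,2S,3R,6S)-2,3-diacetoxy-1,6-dihydroxycyclohex-4-en-1-yl]methyl benzoate | CC(=O)O[C@@H]1C=C[C@H](O)[C@@](O)(COC(=O)c2ccccc2)[C@H]1OC(C)=O | intermediate
19 | [(1S,2S,3R,6S)-2,3-diacetoxy-6-(benzoyloxy)-1-hydroxycyclohex-4-en-1-yl]methyl benzoate | CC(=O)O[C@@H]1C=C[C@H](OC(=O)c2ccccc2)[C@@](O)(COC(=O)c2ccccc2)[C@H]1OC(C)=O | target

Total step count: 12
Longest linear sequence: 12 steps (benzoic acid 1 to 19)

Steps most likely to fail

Step 6. The ligand may discriminate poorly between the two enantiotopic alkenes of this cyclic cis-dienol. The Lewis-acidic metal may also ionise the bis-allylic C1–O bond, after which loss of a C4 proton aromatises the ring, and the second alkene may be oxidised before the first is consumed. The fallback gives up catalytic desymmetrisation for a racemic synthesis with resolution. Setting out from 8, the achiral vanadium-catalysed hydroxyl-directed epoxidation (VO(acac)2, TBHP, 2,6-lutidine, CH2Cl2, 0 °C) would give the racemic syn-epoxide F1. Its enantiomers would be separated by preparative chromatography on a polysaccharide chiral stationary phase, and the (1R,2R,3R) fraction is 9, where the route is rejoined.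

Step 3. The sulfonylimine released during oxygen transfer may capture unreacted enolate, or electron transfer from the electron-rich dienolate may outrun C–O bond formation and lead to aromatisation. The fallback replaces oxygen-atom transfer by acyloxylation. Setting out from 3, the enolate 4 would be treated with dibenzoyl peroxide in THF at −78 °C, which should give methyl 1-(benzoyloxy)cyclohexa-2,5-diene-1-carboxylate F2 by substitution at the peroxide oxygen. LiAlH4 in Et2O would then cleave both ester groups and deliver the diol 6, where the route is rejoined without an added step.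

Step 7. The cyclic ortho-acid may collapse toward the wrong oxygen, or the benzoyl group may wander between O7, O2 and O3 during work-up, so that the acyl group ends on a secondary oxygen. The fallback no longer relies on the regiochemistry of that collapse and instead removes and re-installs the ester. Setting out from 9, the crude product of the opening, containing the O2-benzoyl isomer (1R,2S,3R)-1,3-dihydroxy-1-(hydroxymethyl)cyclohex-5-en-2-yl benzoate F3, would be methanolysed (K2CO3, MeOH, 0 °C) to the tetraol (1R,2S,3R)-1-(hydroxymethyl)cyclohex-5-ene-1,2,3-triol F4. Selective benzoylation of its only primary hydroxyl (BzCl, 2,4,6-collidine, CH2Cl2, −40 °C) would return 12, where the route is rejoined.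

Further compounds

F1 | step 6 | racemic syn-epoxide, 1:1 mixture of 9 and its enantiomer | O1[C@@H]2CC=C[C@@](O)(COC(=O)c3ccccc3)[C@H]12.O1[C@H]2CC=C[C@](O)(COC(=O)c3ccccc3)[C@@H]12
F2 | step 3 | methyl 1-(benzoyloxy)cyclohexa-2,5-diene-1-carboxylate | COC(=O)C1(OC(=O)c2ccccc2)C=CCC=C1
F3 | step 7 | (1R,2S,3R)-1,3-dihydroxy-1-(hydroxymethyl)cyclohex-5-en-2-yl benzoate | O[C@@H]1CC=C[C@@](O)(CO)[C@H]1OC(=O)c1ccccc1
F4 | step 7 | (1R,2S,3R)-1-(hydroxymethyl)cyclohex-5-ene-1,2,3-triol | O[C@@H]1CC=C[C@@](O)(CO)[C@H]1O
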